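(All constants are assumed, and the outcome is calculated.)

In this closed flask a balance holds at every moment: solid substrate left + [starting material] + [target] + [isomer of the product] + 2[side product] stays at the charge.

solid substrate 1.5 M; gas phase 200 mM (held); time 10 d

* the target standing at 10 d, as a percentage of the solid substrate charged
* concentration of dissolved gas in solution at 10 d, in percent of saturation

- in percentages every species weighs as the solid substrate in it: one side product counts as two
- as a solid, counted per litre of solution: solid substrate
- at the start none of the gas is dissolved
- at the start none of the solid substrate is in solution
- run time (flask): 10 d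

    gas phase ⇌ dissolved gas, rate k1*(csat - [dissolved gas]) (k1 = 9.3 × 10⁻⁴ s⁻¹, csat = 200 mM)
    starting material + dissolved gas → target (k2 = 0.0019 M⁻¹ s⁻¹)
    solid substrate ⇌ starting material, rate k3*(cs3 - [starting material]) while solid is left; crystals form when [starting material] > cs3 (cs3 = 0.50 M, k3 = 5.6 × 10⁻⁵ s⁻¹)
    starting material + target → side product (k4 = 3.7 × 10⁻⁶ M⁻¹ s⁻¹)
    target ⇌ isomer of the product (K5 = 0.24, k5 = 1.3 × 10⁻⁵ s⁻¹)

Work in powers of ten. First ask whether the charge gets through. Dissolving at its fastest, the solid substrate needs 0.620 d, which is 1.21 decades below the run time. The gas can enter 6.64 times faster than the solid can dissolve, so take dissolved gas near saturation.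

Then ask what the balance loses to side product. Starting material chooses between dissolved gas and target, and at saturation and full charge the selectivity factor is 68.5, or 1.84 decades. Integrating that choice while [target] grows puts a share 1.46% of the charge into side product, counted double.

So ask how the rest divides. Target and isomer of the product relax at 6.72 × 10⁻⁵ s⁻¹, so the run time lies 1.76 decades above the relaxation time. Take equilibrium, then: with 0.24 as [isomer of the product]/[target], the target's equilibrium share of the pair is 80.6%. This gives 79.5% for the target. Let the gas deficit close with the coefficient 9.3 × 10⁻⁴ s⁻¹ over the time that follows 0.620 d, which gives 100%.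

The forecast says 79.4% and 100%, holding that “dissolved gas returns to saturation”.

The flask gives 79.5% and 100%.

In this flask the relaxation half-life of target and isomer of the product, 0.119 d, is far shorter than the run of 10 d, and the target stands at 79.5% after 5.00 d and 79.5% after 10.0 d. The neighbour flask, left until 2.5 d, holds 1.43% as side product, so the share 80.6% of the remainder comes to 79.4%, and its target reads 79.5%.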